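**Retrosynthetic overview**
1. Ring labels: A = phloroglucinol ring of the benzofuran, B = C2 aryl, C = 2,4-dihydroxybenzoyl ring, D = aryl of the acryloyl unit. All four arenes are bought; the dihydrofuran ring is the only ring made (step 5).
2. End game: target ⇐ removal of six silyl ethers ⇐ α-methylenation of the C7 (ring D)CH2–C=O ketone ⇐ C3 aroyl ketone by thioester/boronic acid coupling (ring C enters last) ⇐ thioester from an N-acyl camphorsultam.
3. Key disconnection: O1–C2 and C3a–C3 together, by an auxiliary-controlled oxidative radical [3+2] annulation of acylphloroglucinol 4 (rings A and D) onto the C=C of N-(4-silyloxycinnamoyl)sultam 10 (ring B). Both stereocentres arise here.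
4. Enabling feature: C3a lies between the oxygen-bearing carbons C4 and C7a of ring A (the enol form of a cyclic 1,3,5-triketone), so one-electron oxidation puts spin on C3a with O1 next to it. C2 is benzylic to the para-oxygenated ring B (cation-stabilising), and C3 is alpha to a carbonyl that can carry the chiral sultam.

Key step: step 5

Remark: the facial sense assigned to the (2R)-sultam (attack on the C-alpha Re face of the non-chelated enoyl sultam) follows the usual model for thermal additions; if the induction proves opposite, the (2S)-sultam is used with no other change.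

Step 1
Reactants: 1 phloroglucinol; 2 4-hydroxyphenylacetic acid
Product: 3 2-(4-hydroxyphenyl)-1-(2,4,6-trihydroxyphenyl)ethan-1-one
Conditions: BF3·OEt2 (neat), 85 °C; aq. NaOAc work-up
Reagents that add atoms: none
Why: Friedel–Crafts C-acylation of the symmetric, very nucleophilic triphenol by the BF3-activated acid (the standard deoxybenzoin synthesis), in which all ring positions are equivalent and the product is deactivated towards a second acylation.

Step 2
Reactants: 3 2-(4-hydroxyphenyl)-1-(2,4,6-trihydroxyphenyl)ethan-1-one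
Product: 4 1-[2,6-dihydroxy-4-(triisopropylsilyloxy)phenyl]-2-[4-(triisopropylsilyloxy)phenyl]ethan-1-one
Conditions: TIPSCl (2.1 equiv), imidazole, DMF, 0 °C to rt
Reagents that add atoms: triisopropylsilyl chloride CC(C)[Si](Cl)(C(C)C)C(C)C
Why: Selective phenol silylation, in which the bulky chlorosilane should take the two unhindered hydroxyls (para-OH of ring A and the ring D OH) and leave the two hindered, hydrogen-bonded hydroxyls that flank the ketone.

Step 3
Reactants: 5 (E)-3-(4-hydroxyphenyl)prop-2-enoic acid (p-coumaric acid)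
Product: 7 (E)-3-[4-(triisopropylsilyloxy)phenyl]prop-2-enoic acid, via silyl ester 6 (not isolated)
Conditions: TIPSCl (2.2 equiv), imidazole, DMF, rt; then AcOH/THF/H2O, rt
Reagents that add atoms: triisopropylsilyl chloride CC(C)[Si](Cl)(C(C)C)C(C)C
Why: Silylation of both acidic OH groups followed by selective hydrolysis of the labile silyl ester, the aryl silyl ether being stable to aqueous acetic acid.

Step 4
Reactants: 7 (E)-3-[4-(triisopropylsilyloxy)phenyl]prop-2-enoic acid; 8 (2R)-bornane-10,2-sultam [(−)-2,10-camphorsultam]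
Product: 10 (2R)-N-{(E)-3-[4-(triisopropylsilyloxy)phenyl]prop-2-enoyl}bornane-10,2-sultam, via acid chloride 9 (not isolated)
Conditions: (COCl)2, cat. DMF, CH2Cl2, 0 °C to rt, evaporate; then 8, Et3N, cat. DMAP, CH2Cl2, 0 °C to rt
Reagents that add atoms: none
Why: N-acylation of the sulfonamide nitrogen by the acid chloride, the standard preparation of N-enoyl sultams, which leaves the E alkene untouched.

Step 5
Reactants: 4 1-[2,6-dihydroxy-4-(triisopropylsilyloxy)phenyl]-2-[4-(triisopropylsilyloxy)phenyl]ethan-1-one; 10 (2R)-N-{(E)-3-[4-(triisopropylsilyloxy)phenyl]prop-2-enoyl}bornane-10,2-sultam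
Product: 11 (2R)-N-{[(2R,3R)-6-hydroxy-4-(triisopropylsilyloxy)-2-[4-(triisopropylsilyloxy)phenyl]-7-{[4-(triisopropylsilyloxy)phenyl]acetyl}-2,3-dihydro-1-benzofuran-3-yl]carbonyl}bornane-10,2-sultam
Conditions: 10 (1.0 equiv), 4 (1.5 equiv), Mn(OAc)3·2H2O (2.2 equiv), degassed AcOH, 60 °C
Reagents that add atoms: none
Why: Proposed new method: Mn(OAc)3 oxidises the chelating 2,6-dihydroxyaryl ketone 4 (the aromatic enol of a cyclic 1,3,5-triketone) to a manganese-bound aryloxyl radical that bonds through C3 to C-alpha of the enoyl sultam 10, and the resulting 4-silyloxybenzylic radical is oxidised by the second equivalent of trivalent manganese to a cation that the adjacent phenol oxygen captures (radical–polar crossover, net oxidative [3+2] annulation with loss of two hydrogens). The closest known reaction type is the Mn(OAc)3-mediated [3+2] annulation of enolised cyclic 1,3-diones with cinnamoyl derivatives, including N-cinnamoyl bornane-10,2-sultams, which gives trans-2-aryl-2,3-dihydrofuran-3-carboxamides with this regiochemistry; what has not been shown is an aromatic acylphloroglucinol as the enol partner. The dihydrofuran ring closes by 5-exo capture of the benzylic cation (the quinone-methide-like C2 next to ring B) by O1, so oxygen ends on the aryl-bearing carbon and ring A on the carbon next to the carbonyl. C3 should be set in the radical addition by the sultam (C=O anti to SO2, s-cis enoyl, one face of C-alpha screened by a sulfonyl oxygen, Re-face attack giving 3R), and C2 in the ring closure, trans to the C3 acyl group (2R). Site selectivity is secured by symmetry and protection: C3 and C5 of 4 are equivalent, the only free oxygens flank the ketone so either choice gives the 7-acyl-6-hydroxy pattern, and the para oxygen is silylated so it cannot close the isomeric ring. Chemoselectivity rests on 4 being far easier to oxidise than 10 or product 11 (4 is used in excess) and on the donor-substituted styrene-type alkene giving a benzylic radical that is readily oxidised.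

Step 6
Reactants: 11 the 6-hydroxy sultam adduct from step 5
Product: 12 (2R)-N-{[(2R,3R)-4,6-bis(triisopropylsilyloxy)-2-[4-(triisopropylsilyloxy)phenyl]-7-{[4-(triisopropylsilyloxy)phenyl]acetyl}-2,3-dihydro-1-benzofuran-3-yl]carbonyl}bornane-10,2-sultam
Conditions: TIPSOTf (1.2 equiv), 2,6-lutidine, CH2Cl2, −40 to 0 °C
Reagents that add atoms: triisopropylsilyl trifluoromethanesulfonate CC(C)[Si](OS(=O)(=O)C(F)(F)F)(C(C)C)C(C)C
Why: Silyl triflate O-silylation of the remaining hydrogen-bonded C6 phenol (faster than enol silylation of the ketone with lutidine as base), so that no free ortho-hydroxyl can later add to the enone.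

Step 7
Reactants: 12 the fully silylated sultam adduct
Product: 13 S-ethyl (2R,3R)-4,6-bis(triisopropylsilyloxy)-2-[4-(triisopropylsilyloxy)phenyl]-7-{[4-(triisopropylsilyloxy)phenyl]acetyl}-2,3-dihydro-1-benzofuran-3-carbothioate
Conditions: EtSH (3 equiv), n-BuLi (1.5 equiv), THF, 0 °C; aq. NH4Cl
Reagents that add atoms: ethanethiol CCS
Why: Thiolate cleavage of the N-acyl sultam (acyl transfer to a soft, weakly basic nucleophile, known for N-acyl sultams and imides), which should give the thioester without disturbing C3 (trans being in any case the stable arrangement) and return the auxiliary.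

Step 8
Reactants: 14 4-bromobenzene-1,3-diol (4-bromoresorcinol)
Product: 15 1-bromo-2,4-bis(triisopropylsilyloxy)benzene
Conditions: TIPSCl (2.3 equiv), imidazole, DMF, rt
Reagents that add atoms: triisopropylsilyl chloride CC(C)[Si](Cl)(C(C)C)C(C)C
Why: Standard silylation of both phenols, giving ring C the same protecting group as the rest of the molecule.

Step 9
Reactants: 15 1-bromo-2,4-bis(triisopropylsilyloxy)benzene
Product: 18 [2,4-bis(triisopropylsilyloxy)phenyl]boronic acid, via aryllithium 16 (not isolated), via lithium arylborate 17 (not isolated)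
Conditions: B(OiPr)3, THF/toluene, −78 °C, then n-BuLi (in situ quench); aq. NH4Cl
Reagents that add atoms: triisopropyl borate CC(C)OB(OC(C)C)OC(C)C; water O
Why: Bromine–lithium exchange with immediate capture of the aryllithium by the borate already present (which leaves no time for silyl migration from oxygen to carbon), then hydrolysis to the boronic acid.

Step 10
Reactants: 13 the S-ethyl thioester; 18 [2,4-bis(triisopropylsilyloxy)phenyl]boronic acid
Product: 19 1-[(2R,3R)-3-[2,4-bis(triisopropylsilyloxy)benzoyl]-4,6-bis(triisopropylsilyloxy)-2-[4-(triisopropylsilyloxy)phenyl]-2,3-dihydro-1-benzofuran-7-yl]-2-[4-(triisopropylsilyloxy)phenyl]ethan-1-one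
Conditions: Pd2(dba)3 (2.5 mol %), P(2-furyl)3 (10 mol %), Cu(O2CC4H3S) (copper thiophene-2-carboxylate, 1.6 equiv), THF, 50 °C
Reagents that add atoms: none
Why: Liebeskind–Srogl coupling (zerovalent palladium inserts into the C–S bond and the monovalent copper carboxylate activates sulfur and boron), a base-free ketone synthesis that should preserve the base-sensitive C3 centre (alpha to the new ketone and beta to the ring oxygen) and leave the C7 ketone alone.

Step 11
Reactants: 19 the diketone from step 10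
Product: 20 1-[(2R,3R)-3-[2,4-bis(triisopropylsilyloxy)benzoyl]-4,6-bis(triisopropylsilyloxy)-2-[4-(triisopropylsilyloxy)phenyl]-2,3-dihydro-1-benzofuran-7-yl]-2-[4-(triisopropylsilyloxy)phenyl]prop-2-en-1-one
Conditions: (CH2O)n, i-Pr2NH·CF3CO2H (1 equiv), CF3CO2H (10 mol %), THF, reflux
Reagents that add atoms: formaldehyde (as paraformaldehyde) C=O
Why: Mannich reaction and in situ β-elimination (α-methylenation of a ketone under mildly acidic conditions), which can give an enone only at the benzylic CH2 of the C7 ketone, since the C3 methine is hindered and its Mannich base could not eliminate, and all phenols are silylated.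

Step 12
Reactants: 20 the hexasilylated enone
Product: 21 1-[(2R,3R)-3-(2,4-dihydroxybenzoyl)-4,6-dihydroxy-2-(4-hydroxyphenyl)-2,3-dihydro-1-benzofuran-7-yl]-2-(4-hydroxyphenyl)prop-2-en-1-one (target)
Conditions: HF·pyridine, pyridine, THF, 0 °C to rt
Reagents that add atoms: none
Why: Fluoride cleavage of the six aryl silyl ethers in a mildly acidic medium, which should keep the liberated C6 phenol protonated (no oxa-Michael closure onto the α-methylene ketone) and leave the alkene and both stereocentres untouched.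

**Compound list**
1 | phloroglucinol | Oc1cc(O)cc(O)c1 | starting material
2 | 4-hydroxyphenylacetic acid | OC(=O)Cc1ccc(O)cc1 | starting material
3 | 2-(4-hydroxyphenyl)-1-(2,4,6-trihydroxyphenyl)ethan-1-one | O=C(Cc1ccc(O)cc1)c1c(O)cc(O)cc1O | intermediate
4 | 1-[2,6-dihydroxy-4-(triisopropylsilyloxy)phenyl]-2-[4-(triisopropylsilyloxy)phenyl]ethan-1-one | O=C(Cc1ccc(O[Si](C(C)C)(C(C)C)C(C)C)cc1)c1c(O)cc(O[Si](C(C)C)(C(C)C)C(C)C)cc1O | intermediate
5 | (E)-3-(4-hydroxyphenyl)prop-2-enoic acid (p-coumaric acid) | OC(=O)/C=C/c1ccc(O)cc1 | starting material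
6 | triisopropylsilyl (E)-3-[4-(triisopropylsilyloxy)phenyl]prop-2-enoate (not isolated) | CC(C)[Si](OC(=O)/C=C/c1ccc(O[Si](C(C)C)(C(C)C)C(C)C)cc1)(C(C)C)C(C)C | intermediate
7 | (E)-3-[4-(triisopropylsilyloxy)phenyl]prop-2-enoic acid | OC(=O)/C=C/c1ccc(O[Si](C(C)C)(C(C)C)C(C)C)cc1 | intermediate
8 | (2R)-bornane-10,2-sultam [(−)-2,10-camphorsultam, (3aS,6R,7aR)] | O=S1(=O)N[C@@H]2C[C@H]3CC[C@]2(C1)C3(C)C | starting material
9 | (E)-3-[4-(triisopropylsilyloxy)phenyl]prop-2-enoyl chloride (not isolated) | ClC(=O)/C=C/c1ccc(O[Si](C(C)C)(C(C)C)C(C)C)cc1 | intermediate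
10 | (2R)-N-{(E)-3-[4-(triisopropylsilyloxy)phenyl]prop-2-enoyl}bornane-10,2-sultam | O=C(/C=C/c1ccc(O[Si](C(C)C)(C(C)C)C(C)C)cc1)N1[C@@H]2C[C@H]3CC[C@]2(CS1(=O)=O)C3(C)C | intermediate
11 | (2R)-N-{[(2R,3R)-6-hydroxy-4-(triisopropylsilyloxy)-2-[4-(triisopropylsilyloxy)phenyl]-7-{[4-(triisopropylsilyloxy)phenyl]acetyl}-2,3-dihydro-1-benzofuran-3-yl]carbonyl}bornane-10,2-sultam | O=C(Cc1ccc(O[Si](C(C)C)(C(C)C)C(C)C)cc1)c1c(O)cc(O[Si](C(C)C)(C(C)C)C(C)C)c2c1O[C@@H](c1ccc(O[Si](C(C)C)(C(C)C)C(C)C)cc1)[C@@H]2C(=O)N4[C@@H]5C[C@H]6CC[C@]5(CS4(=O)=O)C6(C)C | intermediate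
12 | (2R)-N-{[(2R,3R)-4,6-bis(triisopropylsilyloxy)-2-[4-(triisopropylsilyloxy)phenyl]-7-{[4-(triisopropylsilyloxy)phenyl]acetyl}-2,3-dihydro-1-benzofuran-3-yl]carbonyl}bornane-10,2-sultam | O=C(Cc1ccc(O[Si](C(C)C)(C(C)C)C(C)C)cc1)c1c(O[Si](C(C)C)(C(C)C)C(C)C)cc(O[Si](C(C)C)(C(C)C)C(C)C)c2c1O[C@@H](c1ccc(O[Si](C(C)C)(C(C)C)C(C)C)cc1)[C@@H]2C(=O)N4[C@@H]5C[C@H]6CC[C@]5(CS4(=O)=O)C6(C)C | intermediate
13 | S-ethyl (2R,3R)-4,6-bis(triisopropylsilyloxy)-2-[4-(triisopropylsilyloxy)phenyl]-7-{[4-(triisopropylsilyloxy)phenyl]acetyl}-2,3-dihydro-1-benzofuran-3-carbothioate | O=C(Cc1ccc(O[Si](C(C)C)(C(C)C)C(C)C)cc1)c1c(O[Si](C(C)C)(C(C)C)C(C)C)cc(O[Si](C(C)C)(C(C)C)C(C)C)c2c1O[C@@H](c1ccc(O[Si](C(C)C)(C(C)C)C(C)C)cc1)[C@@H]2C(=O)SCC | intermediate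
14 | 4-bromobenzene-1,3-diol (4-bromoresorcinol) | Oc1ccc(Br)c(O)c1 | starting material
15 | 1-bromo-2,4-bis(triisopropylsilyloxy)benzene | CC(C)[Si](Oc1ccc(Br)c(O[Si](C(C)C)(C(C)C)C(C)C)c1)(C(C)C)C(C)C | intermediate
16 | [2,4-bis(triisopropylsilyloxy)phenyl]lithium (not isolated) | [Li]c1ccc(O[Si](C(C)C)(C(C)C)C(C)C)cc1O[Si](C(C)C)(C(C)C)C(C)C | intermediate
17 | lithium [2,4-bis(triisopropylsilyloxy)phenyl]tri(propan-2-yloxy)borate (not isolated) | [Li+].CC(C)O[B-](OC(C)C)(OC(C)C)c1ccc(O[Si](C(C)C)(C(C)C)C(C)C)cc1O[Si](C(C)C)(C(C)C)C(C)C | intermediate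
18 | [2,4-bis(triisopropylsilyloxy)phenyl]boronic acid | OB(O)c1ccc(O[Si](C(C)C)(C(C)C)C(C)C)cc1O[Si](C(C)C)(C(C)C)C(C)C | intermediate
19 | 1-[(2R,3R)-3-[2,4-bis(triisopropylsilyloxy)benzoyl]-4,6-bis(triisopropylsilyloxy)-2-[4-(triisopropylsilyloxy)phenyl]-2,3-dihydro-1-benzofuran-7-yl]-2-[4-(triisopropylsilyloxy)phenyl]ethan-1-one | O=C(Cc1ccc(O[Si](C(C)C)(C(C)C)C(C)C)cc1)c1c(O[Si](C(C)C)(C(C)C)C(C)C)cc(O[Si](C(C)C)(C(C)C)C(C)C)c2c1O[C@@H](c1ccc(O[Si](C(C)C)(C(C)C)C(C)C)cc1)[C@@H]2C(=O)c1ccc(O[Si](C(C)C)(C(C)C)C(C)C)cc1O[Si](C(C)C)(C(C)C)C(C)C | intermediate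
20 | 1-[(2R,3R)-3-[2,4-bis(triisopropylsilyloxy)benzoyl]-4,6-bis(triisopropylsilyloxy)-2-[4-(triisopropylsilyloxy)phenyl]-2,3-dihydro-1-benzofuran-7-yl]-2-[4-(triisopropylsilyloxy)phenyl]prop-2-en-1-one | C=C(C(=O)c1c(O[Si](C(C)C)(C(C)C)C(C)C)cc(O[Si](C(C)C)(C(C)C)C(C)C)c2c1O[C@@H](c1ccc(O[Si](C(C)C)(C(C)C)C(C)C)cc1)[C@@H]2C(=O)c1ccc(O[Si](C(C)C)(C(C)C)C(C)C)cc1O[Si](C(C)C)(C(C)C)C(C)C)c1ccc(O[Si](C(C)C)(C(C)C)C(C)C)cc1 | intermediate
21 | 1-[(2R,3R)-3-(2,4-dihydroxybenzoyl)-4,6-dihydroxy-2-(4-hydroxyphenyl)-2,3-dihydro-1-benzofuran-7-yl]-2-(4-hydroxyphenyl)prop-2-en-1-one | C=C(C(=O)c1c(O)cc(O)c2c1O[C@@H](c1ccc(O)cc1)[C@@H]2C(=O)c1ccc(O)cc1O)c1ccc(O)cc1 | target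

**Totals**
Total step count: 12. Longest linear sequence: 8 steps (1, 2, 5, 6, 7, 10, 11, 12).

**Steps most likely to fail**

Step 5 (Proposed new method). What may go wrong: oxidative self-coupling or over-oxidation of the electron-rich phenol outpaces its addition to the electron-poor acceptor, or the sultam discriminates the two alkene faces poorly. The fallback uses the Ag2O biomimetic phenol coupling that is established for auxiliary-bound 4-hydroxycinnamates and runs through a quinone methide; here it is applied as a cross-coupling with 4. It sets out from 10. HF·pyridine removes the silyl group to give (2R)-N-[(E)-3-(4-hydroxyphenyl)prop-2-enoyl]bornane-10,2-sultam F1. F1 and 4 are then oxidised together with Ag2O in CH2Cl2/acetone at rt. The phenoxyl radical of F1, which carries spin at C-alpha, should couple with the aryloxyl radical of 4, and the resulting para-quinone methide of ring B is closed by the ring A oxygen under the same auxiliary control. This gives (2R)-N-{[(2R,3R)-6-hydroxy-2-(4-hydroxyphenyl)-4-(triisopropylsilyloxy)-7-{[4-(triisopropylsilyloxy)phenyl]acetyl}-2,3-dihydro-1-benzofuran-3-yl]carbonyl}bornane-10,2-sultam F2. TIPSOTf with 2,6-lutidine silylates both free phenols of F2, and the route is rejoined at 12.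

Step 10. What may go wrong: transmetalation of the hindered ortho-silyloxy boronic acid to the branched acyl-palladium is slower than protodeboronation, so the thioester is left unconverted. The fallback replaces the acyl cross-coupling by carbonyl addition and oxidation, and sets out from 13. Fukuyama reduction (Et3SiH, Pd/C, acetone, rt) gives (2R,3R)-4,6-bis(triisopropylsilyloxy)-2-[4-(triisopropylsilyloxy)phenyl]-7-{[4-(triisopropylsilyloxy)phenyl]acetyl}-2,3-dihydro-1-benzofuran-3-carbaldehyde F3. The aryllithium 16, made from 15 with n-BuLi at −78 °C, is transmetalated with ClTi(OiPr)3 to [2,4-bis(triisopropylsilyloxy)phenyl]titanium triisopropoxide F4. F4 should add to the aldehyde and not to the enolisable C7 ketone, giving the carbinol 1-[(2R,3S)-3-{[2,4-bis(triisopropylsilyloxy)phenyl](hydroxy)methyl}-4,6-bis(triisopropylsilyloxy)-2-[4-(triisopropylsilyloxy)phenyl]-2,3-dihydro-1-benzofuran-7-yl]-2-[4-(triisopropylsilyloxy)phenyl]ethan-1-one F5 as a mixture of carbinol epimers, which is of no consequence. Dess–Martin oxidation returns to the route at 19.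

Step 12. What may go wrong: once the C6 phenol is free, its conjugate addition to the α-methylene ketone closes an isoflavanone ring, or pyridine or fluoride adds to the enone. The fallback unveils the enone only after the phenols are free, and sets out from 19 (step 11 is skipped). LiN(SiMe3)2 then PhSeCl (THF, −78 °C) selenenylates the benzylic CH2 of the C7 ketone to give the α-(phenylselanyl) ketone F6. MeI with K2CO3 in MeCN methylates the now acidic selenide carbon to give the α-methyl-α-(phenylselanyl) ketone F7. HF·pyridine removes the six silyl groups from a compound that has no enone, giving 1-[(2R,3R)-3-(2,4-dihydroxybenzoyl)-4,6-dihydroxy-2-(4-hydroxyphenyl)-2,3-dihydro-1-benzofuran-7-yl]-2-(4-hydroxyphenyl)-2-(phenylselanyl)propan-1-one F8. H2O2 (THF, 0 °C) oxidises selenium, and the selenoxide should eliminate syn towards the only β-hydrogens, those of the methyl group, under neutral conditions; this arrives at 21.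

**Further compounds**
F1 | step 5 | (2R)-N-[(E)-3-(4-hydroxyphenyl)prop-2-enoyl]bornane-10,2-sultam | O=C(/C=C/c1ccc(O)cc1)N1[C@@H]2C[C@H]3CC[C@]2(CS1(=O)=O)C3(C)C
F2 | step 5 | (2R)-N-{[(2R,3R)-6-hydroxy-2-(4-hydroxyphenyl)-4-(triisopropylsilyloxy)-7-{[4-(triisopropylsilyloxy)phenyl]acetyl}-2,3-dihydro-1-benzofuran-3-yl]carbonyl}bornane-10,2-sultam | O=C(Cc1ccc(O[Si](C(C)C)(C(C)C)C(C)C)cc1)c1c(O)cc(O[Si](C(C)C)(C(C)C)C(C)C)c2c1O[C@@H](c1ccc(O)cc1)[C@@H]2C(=O)N4[C@@H]5C[C@H]6CC[C@]5(CS4(=O)=O)C6(C)C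
F3 | step 10 | (2R,3R)-4,6-bis(triisopropylsilyloxy)-2-[4-(triisopropylsilyloxy)phenyl]-7-{[4-(triisopropylsilyloxy)phenyl]acetyl}-2,3-dihydro-1-benzofuran-3-carbaldehyde | O=C(Cc1ccc(O[Si](C(C)C)(C(C)C)C(C)C)cc1)c1c(O[Si](C(C)C)(C(C)C)C(C)C)cc(O[Si](C(C)C)(C(C)C)C(C)C)c2c1O[C@@H](c1ccc(O[Si](C(C)C)(C(C)C)C(C)C)cc1)[C@@H]2C=O
F4 | step 10 | [2,4-bis(triisopropylsilyloxy)phenyl]titanium triisopropoxide | CC(C)O[Ti](OC(C)C)(OC(C)C)c1ccc(O[Si](C(C)C)(C(C)C)C(C)C)cc1O[Si](C(C)C)(C(C)C)C(C)C
F5 | step 10 | 1-[(2R,3S)-3-{[2,4-bis(triisopropylsilyloxy)phenyl](hydroxy)methyl}-4,6-bis(triisopropylsilyloxy)-2-[4-(triisopropylsilyloxy)phenyl]-2,3-dihydro-1-benzofuran-7-yl]-2-[4-(triisopropylsilyloxy)phenyl]ethan-1-one (carbinol epimers) | O=C(Cc1ccc(O[Si](C(C)C)(C(C)C)C(C)C)cc1)c1c(O[Si](C(C)C)(C(C)C)C(C)C)cc(O[Si](C(C)C)(C(C)C)C(C)C)c2c1O[C@@H](c1ccc(O[Si](C(C)C)(C(C)C)C(C)C)cc1)[C@@H]2C(O)c1ccc(O[Si](C(C)C)(C(C)C)C(C)C)cc1O[Si](C(C)C)(C(C)C)C(C)C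
F6 | step 12 | 1-[(2R,3R)-3-[2,4-bis(triisopropylsilyloxy)benzoyl]-4,6-bis(triisopropylsilyloxy)-2-[4-(triisopropylsilyloxy)phenyl]-2,3-dihydro-1-benzofuran-7-yl]-2-(phenylselanyl)-2-[4-(triisopropylsilyloxy)phenyl]ethan-1-one (epimers at the selenide carbon) | O=C(C([Se]c1ccccc1)c1ccc(O[Si](C(C)C)(C(C)C)C(C)C)cc1)c1c(O[Si](C(C)C)(C(C)C)C(C)C)cc(O[Si](C(C)C)(C(C)C)C(C)C)c2c1O[C@@H](c1ccc(O[Si](C(C)C)(C(C)C)C(C)C)cc1)[C@@H]2C(=O)c1ccc(O[Si](C(C)C)(C(C)C)C(C)C)cc1O[Si](C(C)C)(C(C)C)C(C)C
F7 | step 12 | 1-[(2R,3R)-3-[2,4-bis(triisopropylsilyloxy)benzoyl]-4,6-bis(triisopropylsilyloxy)-2-[4-(triisopropylsilyloxy)phenyl]-2,3-dihydro-1-benzofuran-7-yl]-2-(phenylselanyl)-2-[4-(triisopropylsilyloxy)phenyl]propan-1-one (epimers at the selenide carbon) | O=C(C(C)([Se]c1ccccc1)c1ccc(O[Si](C(C)C)(C(C)C)C(C)C)cc1)c1c(O[Si](C(C)C)(C(C)C)C(C)C)cc(O[Si](C(C)C)(C(C)C)C(C)C)c2c1O[C@@H](c1ccc(O[Si](C(C)C)(C(C)C)C(C)C)cc1)[C@@H]2C(=O)c1ccc(O[Si](C(C)C)(C(C)C)C(C)C)cc1O[Si](C(C)C)(C(C)C)C(C)C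
F8 | step 12 | 1-[(2R,3R)-3-(2,4-dihydroxybenzoyl)-4,6-dihydroxy-2-(4-hydroxyphenyl)-2,3-dihydro-1-benzofuran-7-yl]-2-(4-hydroxyphenyl)-2-(phenylselanyl)propan-1-one (epimers at the selenide carbon) | O=C(C(C)([Se]c1ccccc1)c1ccc(O)cc1)c1c(O)cc(O)c2c1O[C@@H](c1ccc(O)cc1)[C@@H]2C(=O)c1ccc(O)cc1O
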